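## The problem

The target joins three rings at one quaternary carbon. Ring A is a cyclohexane (C1–C6; C1 carries the acrylic acid unit, C4 the spiro carbon, C5 the lactone carbonyl C7). Ring B is a δ-lactone (C4, C5, C7, O8, C9H2, C1′) cis-fused to ring A. Ring C is a cyclohexanone (C1′ spiro, C2′ ketone, C3′ CH2, C4′ ether CH, C5′ CMe2, C6′ CH) bridged from C4′ to C6′ by O–C11H2, i.e. a 6-oxabicyclo[3.2.1]octan-3-one.

There are six stereocentres. On ring A, C4 and C5 are cis and C1 is trans to both, so in the chair that holds the C1 and C4 substituents equatorial the carbonyl at C5 is axial and epimerisable; this has to be made under kinetic control and then kept away from equilibrating base. C1 can control C4 (1,4-trans, both equatorial) and C4 can control C5, so a single absolute stereocentre on ring A suffices. C1′ is quaternary, carries four different carbon substituents and must be set relative to C4 across a single bond; this is the hardest relay in the molecule. C4′ and C6′ are tied together by the bridge, so only the face of the bridge is open: it lies on the face of C4, which leaves the bulkier C4 equatorial on ring C, and can therefore be left to an equilibrium if C6′ is made epimerisable.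

The β-alkoxy ketone (retro-oxa-Michael), the lactone with its acidic C5–H and the acrylic acid do not tolerate strong base, hydride or soft nucleophiles. An isopropenyl group as precursor of the acrylic acid excludes hydrogenation, ozonolysis, hydroboration and strong protic acid.

The enabling feature is the 1,4-relation in ring C between the oxygen-bearing C4′ and the spiro carbon C1′, which already carries the ring A carbon C4. This is the ipso/para pattern of a 4-alkylphenol. The fourth bond of C1′ goes to C9, a CH2 one oxygen away from the C7 carboxyl group, so a phenoxide para carbon attacking an acyloxymethyl electrophile closes ring B and creates the quaternary centre in one step.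

## Retrosynthesis

**Side chain.** The C–O bonds of the carboxyl group of 28 are cut first, back through the allylic alcohol 27 to the isopropenyl ketone 26. Carrying an acrylate through the route is rejected because it would not survive the enolates, hydride and boryl-copper reagents used on ring C. No skeletal feature is lost. The forward steps must oxidise the vinylic methyl group next to a ketone α-methylene and an allylic ring methine.

**C2′ ketone.** 26 is taken back to the alcohol 25 and its silyl ether 24. A carbonyl at C2′ cannot be present while the bridge is built (it would be a β-diketone with C4′=O), and a free hydroxyl there would compete for the aldehyde, so the oxygen travels as a silyl ether. The forward oxidation must not open the β-alkoxy ketone.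

**Ether bridge.** The C11–H bond of 24 is replaced by OH (lactol 23), and the C4′O–C11 bond is then cut to the hydroxy aldehyde 22, released from the dithiane 21. This cut is preferred to an oxa-Michael closure from a hydroxymethyl group because a formyl group keeps C6′ epimerisable: only the epimer on the face of the C4′ hydroxyl can close, so the bridge forms on the correct face by equilibration. The precursor has one ring and one fixed stereocentre fewer. Step 12 must place the C4′ hydroxyl on the face of C4.

**Oxygen pattern of ring C.** 21 comes from the ketone 20, the silyl ether of the β-hydroxy ketone 19, whose C2′–O bond is cut (through the boronate 18) back to the enone 17. C2′ is the β-carbon of the one enone arm left in 17, so no regiochemical choice arises. Placing this step after the carbon work means that C5′ is the only sp3 α-carbon when the methyl groups are introduced.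

**Carbon substituents of ring C.** The C6′–C11 bond and both C5′–CH3 bonds of 17 are cut (via the monomethyl ketone 16) back to the dienone 14 and 1,3-dithiane 15, which brings C11 at the aldehyde oxidation level. The simplification is large: 14 has no stereocentre in ring C. The price is that its two enone arms are only diastereotopic, so the addition must choose the arm gauche to C5; the face of attack does not matter because C6′ is corrected later.

**Spiro carbon and ring B (key cut).** The C1′–C9 bond of 14 is cut and ring C is rearomatised, giving the chloromethyl ester 13 of a 4-alkylphenol. Cutting the acyl–oxygen bond instead would leave the quaternary carbon still to be made. Cutting C1′–C4 would require substitution at a secondary ring carbon. The chosen cut removes the quaternary centre and one ring together, and leaves a 1,2,5-trisubstituted cyclohexane. The forward reaction must favour C-alkylation at the para carbon over intermolecular O-alkylation.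

**Ester and the cis relationship.** 13 is the chloromethyl ester (reagent 12) of the hydroxy acid 11, obtained from the doubly silicon-protected ester 10. The C5–H bond of 10 is made by protonation of the enolate 9, which arises by conjugate reduction of the enoate 8. Aryl conjugate addition to an enoate lacking the aryl group was rejected: axial entry would put the aryl group cis to an equatorial isopropenyl group. Here C4 is already fixed, and only the direction of protonation has to be controlled.

**Carboxyl carbon.** The C5–C7 bond of 8 is cut to the enol triflate 7, made from the ketone 5 through its kinetic enolate 6. The double bond must be placed away from the aryl-bearing carbon so that C4 stays tetrahedral.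

**Aryl group.** The C4–aryl bond of 5 is cut to (R)-3-isopropenylcyclohexanone 3 and the aryl bromide 4. The α-aryl ketone is epimerisable, so the 1,4-trans relationship of C1 and C4 is set by equilibrium. The forward reaction must arylate the α-methylene remote from the isopropenyl-bearing carbon.

**Absolute configuration.** 3 is cut at the ring–isopropenyl bond to cyclohex-2-en-1-one 1 and the isopropenylboronic ester 2. This is the only step in which a chiral catalyst sets a stereocentre; the others are relayed from it.

## Roads not taken

**Alternative 1:** The cut is inside ring C, between the ketone α-CH2 (C3′) and the ether CH (C4′). The forward key step treats the methyl acetal A1 with TMSOTf, forming its bis(silyl) dienol ether in situ; the terminal dienol carbon adds to the oxocarbenium ion and gives the bicyclic β-keto ester A2.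
- Merits: the complete oxabicycle, gem-dimethyl group and both bridgeheads are made early, in a small fragment, by an intramolecular closure that cannot give the wrong bridge. For ring C it is shorter and safer than the chosen plan.
- Weak points: in A2 the future spiro carbon is a tertiary β-keto ester carbon. It still has to be joined to the secondary ring A carbon C4, with control of C1′ relative to C4 and C5, and its ester has to become C9H2–O. A quaternary–tertiary bond between two hindered fragments, with an epimerisable nucleophile, is the poorest bond of the target to make intermolecularly.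
- Comparison: the chosen plan has this bond from the start as an aryl–alkyl bond and closes C1′–C9 intramolecularly. It pays with the choice between two enone arms.

**Alternative 2:** The cut is the lactone C7–O8 bond together with the O–C11 bond. Both are traced to a carbocyclic precursor A3 in which C7 (ketone) is bonded to C11 (carbinol) and C9 is a free hydroxymethyl group. The forward key step is Pb(OAc)4 cleavage of the α-hydroxy ketone through the hemiketal with the C9 hydroxyl; the ester closes ring B and the released aldehyde lactolises with the C4′ hydroxyl to give A4.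
- Merits: C1′ and C6′ are ring-fusion carbons of a rigid six-six-six tricycle, where annulation stereocontrol is well understood. No arm has to be chosen, and one step forms two rings. In stereocontrol at C1′ and C6′ this road is better than the chosen one.
- Weak points: A3 is as complex as the target (quaternary carbon with hydroxymethyl group, acyloin, β-hydroxy ketone, gem-dimethyl group, five contiguous stereocentres), and A4 still needs a lactol reduction beside a ketone.
- Comparison: the chosen plan sets against it three simple commercial building blocks and an aromatic ring as latent ring C, at the cost of an arm selection that Alternative 2 avoids.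

**Alternative 3:** The cut removes C7 as carbon monoxide (bonds C5–C7 and C7–O8). The forward key step is palladium-catalysed hydrocarbonylation of the cyclohexene A5 with capture of the acyl-palladium species by the neopentyl C9 hydroxyl, giving the lactone A6.
- Merits: ring B is closed last onto a finished oxabicycle, and the malonate side chain avoids the isopropenyl group and its restrictions. Late convergence is at least as good as in the chosen plan.
- Weak points: hydride must add to C6 and acyl to C5 from the face that gives the cis fusion, and palladium hydride chain-walking in a cyclohexene can move the double bond past C1 and C4. A5 again needs the quaternary C1′ joined to an allylic ring A carbon with control. Unmasking the acrylic acid requires saponification beside the lactone.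
- Comparison: the chosen plan offers a ring closure of a well-known type, whose outcome does not depend on the regiochemistry of a metal hydride, and a trivial C1′–C4 bond.

Key step: step 8

Assumption: (R)-BINAP is taken to give the (R)-ketone 3, the sense established for aryl and alkenyl transfer to cyclohex-2-en-1-one; if the sense is opposite, the antipodal ligand is used.

## Route

Step 1
Reactants: 1 cyclohex-2-en-1-one; 2 isopropenylboronic acid pinacol ester
Product: 3 (R)-3-(prop-1-en-2-yl)cyclohexan-1-one
Conditions: [Rh(OH)((R)-binap)]2 (1.5 mol%), KOH (10 mol%), dioxane/H2O (10:1), 35 °C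
Reagents that add atoms: none
Why: Hayashi–Miyaura conjugate addition: the rhodium–BINAP complex transfers the alkenyl group to one enantioface of the enone and the oxa-π-allyl rhodium species is hydrolysed; this is the only stereocentre of the route set by a chiral catalyst.

Step 2
Reactants: 3 (R)-3-(prop-1-en-2-yl)cyclohexan-1-one (1.5 equiv); 4 (4-bromophenoxy)(tert-butyl)dimethylsilane
Product: 5 (2S,5R)-2-[4-(tert-butyldimethylsilyloxy)phenyl]-5-(prop-1-en-2-yl)cyclohexan-1-one
Conditions: Pd(OAc)2 (2 mol%), 2-(dicyclohexylphosphino)-2′-methylbiphenyl (4 mol%), K3PO4, toluene, 80 °C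
Reagents that add atoms: none
Why: Palladium-catalysed ketone α-arylation should take place at the α-methylene remote from the isopropenyl-bearing carbon; the acidic α-aryl centre equilibrates under the basic conditions to the diequatorial trans isomer, which fixes C4 relative to C1.

Step 3
Reactants: 5 (2S,5R)-2-[4-(tert-butyldimethylsilyloxy)phenyl]-5-(prop-1-en-2-yl)cyclohexan-1-one
Product: 7 (3R,6S)-6-[4-(tert-butyldimethylsilyloxy)phenyl]-3-(prop-1-en-2-yl)cyclohex-1-en-1-yl trifluoromethanesulfonate, via kinetic lithium enolate 6 (not isolated)
Conditions: LiN(i-Pr)2, THF, −78 °C; PhNTf2, −78 → 0 °C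
Reagents that add atoms: N-phenylbis(trifluoromethanesulfonimide), O=S(=O)(N(c1ccccc1)S(=O)(=O)C(F)(F)F)C(F)(F)F
Why: Kinetic deprotonation by the hindered amide occurs at the α-methylene, not at the more acidic but shielded benzylic methine, and O-triflation places the double bond away from the aryl-bearing carbon, which stays tetrahedral.

Step 4
Reactants: 7 (3R,6S)-6-[4-(tert-butyldimethylsilyloxy)phenyl]-3-(prop-1-en-2-yl)cyclohex-1-en-1-yl trifluoromethanesulfonate
Product: 8 2-(trimethylsilyl)ethyl (3R,6S)-6-[4-(tert-butyldimethylsilyloxy)phenyl]-3-(prop-1-en-2-yl)cyclohex-1-ene-1-carboxylate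
Conditions: Pd(OAc)2 (5 mol%), 1,1′-bis(diphenylphosphino)ferrocene (6 mol%), CO (1 atm), Me3SiCH2CH2OH, Et3N, DMF, 60 °C
Reagents that add atoms: carbon monoxide, [C-]#[O+]; 2-(trimethylsilyl)ethanol, C[Si](C)(C)CCO
Why: Palladium-catalysed alkoxycarbonylation of an enol triflate (oxidative addition, CO insertion, alcoholysis) installs C7; the 2-(trimethylsilyl)ethyl ester is chosen because fluoride later frees the acid without basic hydrolysis.

Step 5
Reactants: 8 2-(trimethylsilyl)ethyl (3R,6S)-6-[4-(tert-butyldimethylsilyloxy)phenyl]-3-(prop-1-en-2-yl)cyclohex-1-ene-1-carboxylate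
Product: 10 2-(trimethylsilyl)ethyl (1S,2R,5R)-2-[4-(tert-butyldimethylsilyloxy)phenyl]-5-(prop-1-en-2-yl)cyclohexane-1-carboxylate, via exocyclic lithium ester enolate 9 (not isolated)
Conditions: LiBH(s-Bu)3, THF, −78 °C; AcOH, −78 °C
Reagents that add atoms: none
Why: Conjugate reduction of the enoate by the trialkylborohydride gives the exocyclic ester enolate 9, whose chair holds aryl and isopropenyl equatorial; kinetic protonation of exocyclic enolates occurs preferentially from the equatorial direction, which places the ester axial, cis to the aryl group and trans to the isopropenyl group.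

Step 6
Reactants: 10 2-(trimethylsilyl)ethyl (1S,2R,5R)-2-[4-(tert-butyldimethylsilyloxy)phenyl]-5-(prop-1-en-2-yl)cyclohexane-1-carboxylate
Product: 11 (1S,2R,5R)-2-(4-hydroxyphenyl)-5-(prop-1-en-2-yl)cyclohexane-1-carboxylic acid
Conditions: Bu4NF, THF, 0 → 40 °C
Reagents that add atoms: none
Why: Fluoride cleaves the aryl silyl ether and, by β-elimination of ethene and fluorotrimethylsilane, the 2-(trimethylsilyl)ethyl ester; the carboxylate formed does not enolise under these conditions, so the cis configuration is kept.

Step 7
Reactants: 11 (1S,2R,5R)-2-(4-hydroxyphenyl)-5-(prop-1-en-2-yl)cyclohexane-1-carboxylic acid; 12 chloromethyl chlorosulfate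
Product: 13 chloromethyl (1S,2R,5R)-2-(4-hydroxyphenyl)-5-(prop-1-en-2-yl)cyclohexane-1-carboxylate
Conditions: NaHCO3, Bu4NHSO4 (10 mol%), CH2Cl2/H2O, 0 °C → rt
Reagents that add atoms: none
Why: Phase-transfer O-alkylation of the carboxylate, in which chlorosulfate is displaced in preference to chloride; hydrogen carbonate ionises only the carboxylic acid, so the phenol stays free.

Step 8
Reactants: 13 chloromethyl (1S,2R,5R)-2-(4-hydroxyphenyl)-5-(prop-1-en-2-yl)cyclohexane-1-carboxylate
Product: 14 (4aR,7R,8aS)-7-(prop-1-en-2-yl)hexahydrospiro[isochromane-4,1′-cyclohexa[2,5]diene]-1,4′-dione (cis-fused δ-lactone, spiro cyclohexa-2,5-dienone)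
Conditions: Cs2CO3, NaI (20 mol%), MeCN, slow addition to 2 mM, 60 °C
Reagents that add atoms: none
Why: Cs2CO3 forms the phenoxide, whose para carbon (the one that already carries ring A) attacks the CH2 of the chloromethyl ester with loss of halide, an intramolecular SN2 alkylation that breaks aromaticity and forms the C1′–C9 bond. The closest known reaction type is the intramolecular para-alkylation of phenoxides by tethered halides or sulfonates to spirocyclohexadienones (Winstein–Masamune Ar1-6 alkylation); an acyloxymethyl halide is a more reactive electrophile than those usually employed and can neither enolise nor eliminate. Ring B closes in a 6-exo-tet mode, with the equatorial aryl group and the axial ester of the cis isomer bringing C9 over the ipso carbon. No stereocentre is created, because C1′ carries two identical enone arms. The selectivity required is C- over O-alkylation: the phenoxide oxygen cannot reach its own tether, so O-alkylation can only be intermolecular and is suppressed by slow addition at high dilution. The closure must pass through the less stable E geometry of the ester, which is why the more reactive iodomethyl ester is generated in situ with NaI and the mixture is warmed.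

Step 9
Reactants: 14 spiro dienone lactone; 15 1,3-dithiane
Product: 17 spiro lactone of 14 in which ring C is 6′-(1,3-dithian-2-yl)-5′,5′-dimethylcyclohex-2′-en-4′-one (C6′ is the ring C carbon gauche to C5; dithianyl on the face of C9), via monomethyl ketone 16 (not isolated)
Conditions: n-BuLi, THF, −30 °C; HMPA, −78 °C, then 14; MeI, −78 °C; KN(SiMe3)2, −78 °C; MeI, −78 → 0 °C
Reagents that add atoms: iodomethane, CI
Why: Conjugate addition of a sulfur-stabilised formyl anion equivalent, steered to the 1,4-mode by HMPA, is followed by C-methylation of the cross-conjugated enolate and a second deprotonation–methylation at the only sp3 α-carbon. The spiro carbon becomes a stereocentre here: attack is expected on the face of C9 (anti to the ring A methine C4) and at the arm next to the ring oxygen O8, the one β-carbon on that face not flanked by a C–H bond of C9. The configuration at C6′ is provisional and is corrected in step 13.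

Step 10
Reactants: 17 dithianyl dimethyl enone
Product: 19 spiro lactone in which ring C is 6′-(1,3-dithian-2-yl)-2′-hydroxy-5′,5′-dimethylcyclohexan-4′-one (hydroxyl on the face of C4), via β-boryl ketone 18 (not isolated)
Conditions: CuCl (10 mol%), Xantphos (10 mol%), NaOt-Bu (15 mol%), B2pin2, i-PrOH, THF, rt; then NaBO3·4H2O, THF/H2O, rt
Reagents that add atoms: bis(pinacolato)diboron, CC1(C)OB(OC1(C)C)B1OC(C)(C)C(C)(C)O1; sodium perborate, [Na+].[O-]OB=O
Why: Copper-catalysed conjugate borylation of the remaining enone (boryl-copper addition at C2′, protonation of the enolate) and oxidation of the C–B bond with retention give the β-hydroxy ketone; the configuration at C2′ (addition anti to the axial C9) is immaterial because this carbon ends as the ketone.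

Step 11
Reactants: 19 β-hydroxy ketone
Product: 20 tert-butyldimethylsilyl ether of 19 at the C2′ oxygen
Conditions: t-BuMe2SiOTf, 2,6-lutidine, CH2Cl2, −78 → 0 °C
Reagents that add atoms: tert-butyldimethylsilyl trifluoromethanesulfonate, CC(C)(C)[Si](C)(C)OS(=O)(=O)C(F)(F)F
Why: Silylation of the secondary alcohol by the silyl triflate and a hindered pyridine base is fast at low temperature and avoids β-elimination; the ether keeps this oxygen from competing for the aldehyde in step 13.

Step 12
Reactants: 20 silyloxy ketone
Product: 21 C4′ alcohol of 20 (hydroxyl on the face of C4, cis to the C2′ silyloxy group)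
Conditions: LiBH(s-Bu)3, THF, −78 → −20 °C
Reagents that add atoms: none
Why: Hydride reduction of a ketone flanked by a quaternary carbon: the axial face is screened by the axial silyloxy group at C2′, so the bulky borohydride enters along the equatorial direction and gives the axial alcohol on the face of C4, as in the reduction of 4,4-dimethyl-3-oxo terpenoids.

Step 13
Reactants: 21 dithianyl alcohol
Product: 23 bridged lactol (C4′–O–C11H(OH)–C6′, bridge on the face of C4, both anomers), via hydroxy aldehyde 22 (not isolated)
Conditions: MeI, CaCO3, MeCN/H2O (9:1), 45 °C; then DBU (0.3 equiv), toluene, 40 °C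
Reagents that add atoms: water, O
Why: Alkylative hydrolysis of the dithiane frees the aldehyde 22 and DBU equilibrates its α-carbon C6′. Only the epimer with the formyl group on the face of the C4′ hydroxyl can close to the five-membered lactol (5-exo-trig), so ring–chain tautomerism, helped by the gem-dimethyl group, drains the mixture into 23 and sets C6′ under thermodynamic control.

Step 14
Reactants: 23 bridged lactol
Product: 24 bridged ether (6-oxabicyclo[3.2.1]octane with the C2′ silyloxy group)
Conditions: Et3SiH, BF3·OEt2, CH2Cl2, −78 → −30 °C
Reagents that add atoms: none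
Why: Ionic reduction of a lactol: BF3·OEt2 ionises it to the bicyclic oxocarbenium ion and Et3SiH delivers hydride to C11; at low temperature the isopropenyl group and the silyl ether are not affected.

Step 15
Reactants: 24 silyl ether
Product: 25 C2′ alcohol
Conditions: Bu4NF, THF, rt → 45 °C
Reagents that add atoms: none
Why: Fluoride-induced cleavage of the silyl ether; no base-sensitive β-alkoxy ketone is present yet.

Step 16
Reactants: 25 C2′ alcohol
Product: 26 isopropenyl ketone (the target skeleton with a methyl group in place of the carboxyl group)
Conditions: Dess–Martin periodinane, CH2Cl2, rt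
Reagents that add atoms: none
Why: Dess–Martin oxidation of the secondary alcohol under neutral conditions gives the β-alkoxy ketone without retro-oxa-Michael opening of the bridge.

Step 17
Reactants: 26 isopropenyl ketone
Product: 27 allylic alcohol (2-substituted prop-2-en-1-ol side chain at C1)
Conditions: SeO2 (30 mol%), t-BuOOH, CH2Cl2, rt
Reagents that add atoms: selenium dioxide, O=[Se]=O; tert-butyl hydroperoxide, CC(C)(C)OO
Why: Catalytic SeO2 allylic oxidation (ene reaction, then 2,3-sigmatropic shift) attacks the methyl group of the 1,1-disubstituted alkene in preference to the hindered ring methine and, at room temperature, leaves the ketone α-methylene alone; any enal formed is carried into step 18.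

Step 18
Reactants: 27 allylic alcohol
Product: 28 CNP0268721.1
Conditions: TEMPO (10 mol%), NaOCl (5 mol%), NaClO2, MeCN/phosphate buffer (pH 6.7), 35 °C
Reagents that add atoms: sodium chlorite, [Na+].[O-]Cl=O
Why: TEMPO-mediated oxidation of the allylic alcohol to the enal, with chlorite oxidation of the aldehyde in the same pot, gives the acrylic acid; the buffered medium spares the lactone and the β-alkoxy ketone.

## Compound list

1 | cyclohex-2-en-1-one | O=C1C=CCCC1 | starting material
2 | isopropenylboronic acid pinacol ester | CC(=C)B1OC(C)(C)C(C)(C)O1 | starting material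
3 | (R)-3-(prop-1-en-2-yl)cyclohexan-1-one | C=C(C)[C@@H]1CCCC(=O)C1 | intermediate
4 | (4-bromophenoxy)(tert-butyl)dimethylsilane | CC(C)(C)[Si](C)(C)Oc1ccc(Br)cc1 | starting material
5 | (2S,5R)-2-[4-(tert-butyldimethylsilyloxy)phenyl]-5-(prop-1-en-2-yl)cyclohexan-1-one (aryl and isopropenyl trans) | C=C(C)[C@@H]1CC[C@@H](c2ccc(O[Si](C)(C)C(C)(C)C)cc2)C(=O)C1 | intermediate
6 | lithium (3R,6S)-6-[4-(tert-butyldimethylsilyloxy)phenyl]-3-(prop-1-en-2-yl)cyclohex-1-en-1-olate | C=C(C)[C@@H]1CC[C@@H](c2ccc(O[Si](C)(C)C(C)(C)C)cc2)C([O-])=C1.[Li+] | intermediate
7 | (3R,6S)-6-[4-(tert-butyldimethylsilyloxy)phenyl]-3-(prop-1-en-2-yl)cyclohex-1-en-1-yl trifluoromethanesulfonate | C=C(C)[C@@H]1CC[C@@H](c2ccc(O[Si](C)(C)C(C)(C)C)cc2)C(OS(=O)(=O)C(F)(F)F)=C1 | intermediate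
8 | 2-(trimethylsilyl)ethyl (3R,6S)-6-[4-(tert-butyldimethylsilyloxy)phenyl]-3-(prop-1-en-2-yl)cyclohex-1-ene-1-carboxylate | C=C(C)[C@@H]1CC[C@@H](c2ccc(O[Si](C)(C)C(C)(C)C)cc2)C(C(=O)OCC[Si](C)(C)C)=C1 | intermediate
9 | lithium ester enolate of 10 (exocyclic C5=C7 double bond) | C=C(C)[C@@H]1CC[C@@H](c2ccc(O[Si](C)(C)C(C)(C)C)cc2)C(C1)=C([O-])OCC[Si](C)(C)C.[Li+] | intermediate
10 | 2-(trimethylsilyl)ethyl (1S,2R,5R)-2-[4-(tert-butyldimethylsilyloxy)phenyl]-5-(prop-1-en-2-yl)cyclohexane-1-carboxylate (aryl and ester cis, isopropenyl trans to both) | C=C(C)[C@@H]1CC[C@@H](c2ccc(O[Si](C)(C)C(C)(C)C)cc2)[C@H](C1)C(=O)OCC[Si](C)(C)C | intermediate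
11 | (1S,2R,5R)-2-(4-hydroxyphenyl)-5-(prop-1-en-2-yl)cyclohexane-1-carboxylic acid | C=C(C)[C@@H]1CC[C@@H](c2ccc(O)cc2)[C@H](C1)C(=O)O | intermediate
12 | chloromethyl chlorosulfate | ClCOS(Cl)(=O)=O | starting material
13 | chloromethyl (1S,2R,5R)-2-(4-hydroxyphenyl)-5-(prop-1-en-2-yl)cyclohexane-1-carboxylate | C=C(C)[C@@H]1CC[C@@H](c2ccc(O)cc2)[C@H](C1)C(=O)OCCl | intermediate
14 | (4aR,7R,8aS)-7-(prop-1-en-2-yl)hexahydrospiro[isochromane-4,1′-cyclohexa[2,5]diene]-1,4′-dione (cis-fused spiro dienone lactone) | C=C(C)[C@@H]1CC[C@@H]2[C@H](C1)C(=O)OCC21C=CC(=O)C=C1 | intermediate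
15 | 1,3-dithiane | C1CSCSC1 | starting material
16 | spiro lactone with ring C as 6′-(1,3-dithian-2-yl)-5′-methylcyclohex-2′-en-4′-one (epimers at C5′) | C=C(C)[C@@H]1CC[C@@H]2[C@H](C1)C(=O)OC[C@]21C=CC(=O)C(C)[C@H]1C1SCCCS1 | intermediate
17 | spiro lactone with ring C as 6′-(1,3-dithian-2-yl)-5′,5′-dimethylcyclohex-2′-en-4′-one (C6′ gauche to C5; dithianyl on the face of C9) | C=C(C)[C@@H]1CC[C@@H]2[C@H](C1)C(=O)OC[C@]21C=CC(=O)C(C)(C)[C@H]1C1SCCCS1 | intermediate
18 | 2′-(pinacolatoboryl) derivative: ring C as 6′-(1,3-dithian-2-yl)-5′,5′-dimethyl-2′-(4,4,5,5-tetramethyl-1,3,2-dioxaborolan-2-yl)cyclohexan-4′-one (boron on the face of C4) | C=C(C)[C@@H]1CC[C@@H]2[C@H](C1)C(=O)OC[C@]21[C@H](B3OC(C)(C)C(C)(C)O3)CC(=O)C(C)(C)[C@H]1C1SCCCS1 | intermediate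
19 | 2′-hydroxy ketone: ring C as 6′-(1,3-dithian-2-yl)-2′-hydroxy-5′,5′-dimethylcyclohexan-4′-one (hydroxyl on the face of C4) | C=C(C)[C@@H]1CC[C@@H]2[C@H](C1)C(=O)OC[C@]21[C@H](O)CC(=O)C(C)(C)[C@H]1C1SCCCS1 | intermediate
20 | 2′-(tert-butyldimethylsilyloxy) ketone (silyl ether of 19) | C=C(C)[C@@H]1CC[C@@H]2[C@H](C1)C(=O)OC[C@]21[C@H](O[Si](C)(C)C(C)(C)C)CC(=O)C(C)(C)[C@H]1C1SCCCS1 | intermediate
21 | 4′-alcohol of 20 (C4′ hydroxyl on the face of C4, cis to the C2′ silyloxy group; dithianyl on the face of C9) | C=C(C)[C@@H]1CC[C@@H]2[C@H](C1)C(=O)OC[C@]21[C@H](O[Si](C)(C)C(C)(C)C)C[C@H](O)C(C)(C)[C@H]1C1SCCCS1 | intermediate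
22 | hydroxy aldehyde: 21 with a formyl group in place of the dithianyl group (formyl on the face of C9 before epimerisation) | C=C(C)[C@@H]1CC[C@@H]2[C@H](C1)C(=O)OC[C@]21[C@H](O[Si](C)(C)C(C)(C)C)C[C@H](O)C(C)(C)[C@H]1C=O | intermediate
23 | bridged lactol: 2′-silyloxy-8,8-dimethyl-6-oxabicyclo[3.2.1]octan-7-ol spiro-fused to the lactone (bridge on the face of C4; anomers) | C=C(C)[C@@H]1CC[C@@H]2[C@H](C1)C(=O)OC[C@]21[C@H](O[Si](C)(C)C(C)(C)C)C[C@@H]2OC(O)[C@H]1C2(C)C | intermediate
24 | bridged ether: 23 with C11H2 in place of C11H(OH) | C=C(C)[C@@H]1CC[C@@H]2[C@H](C1)C(=O)OC[C@]21[C@H](O[Si](C)(C)C(C)(C)C)C[C@@H]2OC[C@H]1C2(C)C | intermediate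
25 | 2′-alcohol: 24 without the silyl group | C=C(C)[C@@H]1CC[C@@H]2[C@H](C1)C(=O)OC[C@]21[C@H](O)C[C@@H]2OC[C@H]1C2(C)C | intermediate
26 | isopropenyl ketone: target skeleton with CH3 in place of CO2H | C=C(C)[C@@H]1CC[C@@H]2[C@H](C1)C(=O)OC[C@]21C(=O)C[C@@H]2OC[C@H]1C2(C)C | intermediate
27 | allylic alcohol: target skeleton with CH2OH in place of CO2H | C=C(CO)[C@@H]1CC[C@@H]2[C@H](C1)C(=O)OC[C@]21C(=O)C[C@@H]2OC[C@H]1C2(C)C | intermediate
28 | CNP0268721.1 | C=C(C(=O)O)[C@@H]1CC[C@@H]2[C@H](C1)C(=O)OC[C@]21C(=O)C[C@@H]2OC[C@H]1C2(C)C | target

## Step count and least certain steps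

Total: 18 steps. Longest linear sequence: 18 steps from 1; compounds 2, 4, 12 and 15 enter as single reagents.

**Step 8 (key step).** The most likely failure is slow ring closure relative to intermolecular O-alkylation and to loss of the chloromethyl group to adventitious nucleophiles. The ester must leave its preferred Z geometry to bring C9 over the ipso carbon, and six-membered Ar1-6 closures are slower than five-membered ones. Fallback: change the nucleophile from a phenoxide to a neutral arene and the electrophile from a halide to a cation. It sets out from 13, which is silylated (t-BuMe2SiCl, imidazole) to chloromethyl (1S,2R,5R)-2-[4-(tert-butyldimethylsilyloxy)phenyl]-5-(prop-1-en-2-yl)cyclohexane-1-carboxylate F1. Ionisation with AgOTf and 2,6-di-tert-butylpyridine in (CF3)2CHOH/CH2Cl2 generates the acyloxymethyl cation, which is attacked at the ipso carbon (dearomatising ipso-Friedel–Crafts alkylation). Loss of the silyl group from the oxocarbenium ion returns to the route at 14. No phenoxide is present, so O-alkylation cannot occur.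

**Step 9.** The most likely failure is poor discrimination between the two enone arms, and to a lesser degree between the two faces, because the chirality of ring A reaches the β-carbons only through second-sphere contacts (O8 against a C–H bond of C9). Fallback: reagent control in place of substrate control. It sets out from 14, which is treated with formaldehyde 1-amino-2-(methoxymethyl)pyrrolidine hydrazone (of the handedness required to take the arm gauche to C5) and t-BuMe2SiOTf, a chiral neutral formyl anion equivalent that reads the prochiral dienone. This gives the silyl dienol ether hydrazone F2, hydrolysed on aqueous work-up to the 6′-hydrazonomethyl enone F3. Exchange with propane-1,3-dithiol and BF3·OEt2 gives the 6′-(1,3-dithian-2-yl) enone without methyl groups F4. Two rounds of KN(SiMe3)2/MeI return to the route at 17.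

**Step 5.** The most likely failure is protonation of the enolate from the axial direction, or through the chair with axial aryl and isopropenyl groups, which gives the all-equatorial trans ester; 1,2-reduction of the hindered enoate is a second risk. Fallback: syn delivery of hydrogen in place of enolate protonation. It sets out from 8, which is desilylated with Bu4NF to (3R,6S)-6-(4-hydroxyphenyl)-3-(prop-1-en-2-yl)cyclohex-1-ene-1-carboxylic acid F5. Carboxylate-directed hydrogenation with Ru(OAc)2(binap) under H2 in MeOH adds hydrogen to the conjugated double bond from the face anti to the allylic aryl group. A catalyst that needs the coordinating carboxylate should leave the isolated isopropenyl group alone. The fallback returns to the route at 11.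

**Step 2.** The most likely failure is arylation at the other α-methylene (next to the isopropenyl-bearing carbon) or diarylation, since both α-positions are secondary. Fallback: fix the regiochemistry before the stereocentre is made. It sets out from 1, whose kinetic α′-enolate (LiN(i-Pr)2, then ZnCl2) is arylated with 4 under Pd(dba)2/P(t-Bu)3 catalysis to racemic 6-[4-(tert-butyldimethylsilyloxy)phenyl]cyclohex-2-en-1-one F6. Conjugate addition of 2 under the conditions of step 1 sets the isopropenyl-bearing centre by catalyst control in both enantiomers of F6. Treatment with DBU equilibrates the labile α-aryl centre to the trans isomer and returns to the route at 5.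

**Step 13.** The most likely failure is that the aldehyde does not epimerise under mild base, because its α-hydrogen lies between two quaternary carbons, so the lactol does not close. Fallback: acid-catalysed acetal chemistry in place of base-mediated enolisation. It sets out from 21, whose dithiane is exchanged with PhI(OCOCF3)2 in MeOH to the hydroxy dimethyl acetal F7. Camphorsulfonic acid in toluene at 60 °C equilibrates C6′ through the enol ether and closes the bridged methyl acetal F8. Reduction with Et3SiH/BF3·OEt2 returns to the route at 24.

## Further compounds

F1 | step 8 | chloromethyl (1S,2R,5R)-2-[4-(tert-butyldimethylsilyloxy)phenyl]-5-(prop-1-en-2-yl)cyclohexane-1-carboxylate | C=C(C)[C@@H]1CC[C@@H](c2ccc(O[Si](C)(C)C(C)(C)C)cc2)[C@H](C1)C(=O)OCCl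
F2 | step 9 | silyl dienol ether of the hydrazone adduct (ring C as 4′-(tert-butyldimethylsilyloxy)cyclohexa-2′,4′-diene carrying the RAMP- or SAMP-hydrazonomethyl group at C6′; the SMILES of F2 and F3 omit the stereocentre of the auxiliary) | C=C(C)[C@@H]1CC[C@@H]2[C@H](C1)C(=O)OC[C@]21C=CC(O[Si](C)(C)C(C)(C)C)=C[C@H]1/C=N/N1CCCC1COC
F3 | step 9 | 6′-hydrazonomethyl enone (ring C as cyclohex-2′-en-4′-one carrying the RAMP- or SAMP-hydrazonomethyl group at C6′) | C=C(C)[C@@H]1CC[C@@H]2[C@H](C1)C(=O)OC[C@]21C=CC(=O)C[C@H]1/C=N/N1CCCC1COC
F4 | step 9 | 6′-(1,3-dithian-2-yl) enone without methyl groups | C=C(C)[C@@H]1CC[C@@H]2[C@H](C1)C(=O)OC[C@]21C=CC(=O)C[C@H]1C1SCCCS1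
F5 | step 5 | (3R,6S)-6-(4-hydroxyphenyl)-3-(prop-1-en-2-yl)cyclohex-1-ene-1-carboxylic acid | C=C(C)[C@@H]1CC[C@@H](c2ccc(O)cc2)C(C(=O)O)=C1
F6 | step 2 | racemic 6-[4-(tert-butyldimethylsilyloxy)phenyl]cyclohex-2-en-1-one | O=C1C=CCCC1c1ccc(O[Si](C)(C)C(C)(C)C)cc1
F7 | step 13 | hydroxy dimethyl acetal (21 with CH(OMe)2 in place of the dithianyl group) | C=C(C)[C@@H]1CC[C@@H]2[C@H](C1)C(=O)OC[C@]21[C@H](O[Si](C)(C)C(C)(C)C)C[C@H](O)C(C)(C)[C@H]1C(OC)OC
F8 | step 13 | bridged methyl acetal (23 with OMe in place of the lactol OH) | C=C(C)[C@@H]1CC[C@@H]2[C@H](C1)C(=O)OC[C@]21[C@H](O[Si](C)(C)C(C)(C)C)C[C@@H]2OC(OC)[C@H]1C2(C)C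
A1 | alternative 1 | methyl 2-(5-methoxy-4,4-dimethyloxolan-3-yl)-3-oxobutanoate (ring C3 configured as in A2; acetal and α-carbon unassigned) | COC(=O)C(C(C)=O)[C@H]1COC(OC)C1(C)C
A2 | alternative 1 | methyl 8,8-dimethyl-3-oxo-6-oxabicyclo[3.2.1]octane-2-carboxylate | COC(=O)[C@@H]1C(=O)C[C@@H]2OC[C@H]1C2(C)C
A3 | alternative 2 | tricyclic α-hydroxy ketone with C7 (ketone) bonded to C11 (carbinol), free C9 hydroxymethyl group and C4′ hydroxyl | C=C(C)[C@@H]1CC[C@@H]2[C@H](C1)C(=O)C(O)[C@H]3C(C)(C)[C@@H](O)CC(=O)[C@@]23CO
A4 | alternative 2 | spirolactone bridged lactol (one anomer) | C=C(C)[C@@H]1CC[C@@H]2[C@H](C1)C(=O)OC[C@]21C(=O)C[C@@H]2O[C@@H](O)[C@H]1C2(C)C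
A5 | alternative 3 | cyclohexene (C5=C6) carrying the malonate at C1 and, at C4, the oxabicyclic ketone with a free C9 hydroxymethyl group | COC(=O)C(C(=O)OC)[C@@H]1CC[C@H](C=C1)[C@]3(CO)C(=O)C[C@@H]4OC[C@H]3C4(C)C
A6 | alternative 3 | spirolactone with the malonate side chain | COC(=O)C(C(=O)OC)[C@@H]1CC[C@@H]2[C@H](C1)C(=O)OC[C@]21C(=O)C[C@@H]2OC[C@H]1C2(C)C
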